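**Retrosynthetic overview** (ring A = the trioxygenated ring, ring B = the 4-hydroxyphenyl ring, C1–C7 = the heptenyl chain)
1. The chalcone C=C is cut last (Claisen–Schmidt condensation with benzaldehyde), so no enone competes for the alkenylboron reagent in the key step.
2. Key disconnection: both bonds at C1 (ring A–C1 and C1–C2) are cut at once. An acylphloroglucinol methyl ether, an aromatic aldehyde and an (E)-alkenylboronic acid are joined in one pot through a dearomatised ortho-quinone methide of ring A, with a chiral biphenol setting C1.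
3. The alkenylboronic acid comes from hydroboration of a homopropargylic alcohol, whose C5 carbinol centre is set by catalytic asymmetric propargylation of 3-phenylpropanal.
4. No ring is formed: all three benzene rings are bought; ring A is only dearomatised and rearomatised in the key step.

Assumption: the sense of induction of the chiral catalyst of step 1 is assigned by analogy with its known reactions; if it gives the opposite sense, the mirror-image catalyst is used and nothing else changes. In step 3, the biphenol enantiomer that sets C1 as R is chosen by trial.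

**Route**

Step 1
Reactants: 1 3-phenylpropanal; 2 allenylboronic acid pinacol ester
Product: 4 (S)-1-phenylhex-5-yn-3-ol, via borate ester 3 (not isolated)
Conditions: (R)-TRIP [(R)-3,3'-bis(2,4,6-triisopropylphenyl)-1,1'-binaphthyl-2,2'-diyl hydrogen phosphate] (5 mol %), 4 Å MS, cyclohexane, rt, 24 h; then aqueous work-up
Reagents that add atoms: none
Why: Chiral phosphoric acid-catalysed asymmetric propargylboration (allenyl-to-propargyl SE2' transfer through a closed six-membered transition state); the acid activates the boronate and directs attack to the Re face of the aldehyde, which sets the S carbinol (C5 of the target).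

Step 2
Reactants: 4 (S)-1-phenylhex-5-yn-3-ol
Product: 6 [(1E,4S)-4-hydroxy-6-phenylhex-1-en-1-yl]boronic acid, via bis-catecholboryl adduct 5 (not isolated)
Conditions: catecholborane (2.5 equiv), dicyclohexylborane (10 mol %), THF, 0 °C to rt, 6 h; then H2O, rt, 2 h; solid washed with cold water
Reagents that add atoms: catecholborane B1Oc2ccccc2O1; water O
Why: Alkyne hydroboration (dialkylborane-catalysed, catecholborane as the stoichiometric hydride source): the alcohol is first O-borylated in the flask, syn anti-Markovnikov addition to the terminal alkyne then gives only the E-alkenylboronate, and water hydrolyses both catechol esters without touching the carbinol centre.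

Step 3
Reactants: 6 [(1E,4S)-4-hydroxy-6-phenylhex-1-en-1-yl]boronic acid; 7 1-(2,4-dihydroxy-6-methoxyphenyl)ethanone; 8 4-formylphenyl acetate
Product: 11 4-[(1R,2E,5S)-1-(3-acetyl-2,6-dihydroxy-4-methoxyphenyl)-5-hydroxy-7-phenylhept-2-en-1-yl]phenyl acetate, via benzhydrol 9 (not isolated), via ortho-quinone methide 10 (not isolated)
Conditions: 7 (1.0 equiv), 8 (1.1 equiv), 6 (1.5 equiv, pre-dried over 4 Å MS), 3,3'-dibromo-1,1'-bi-2-naphthol (20 mol %, enantiomer chosen for the 1R configuration of 11), 4 Å MS, PhCF3, Ar, 45 °C, 48 h; then aq. NH4Cl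
Reagents that add atoms: none
Why: Proposed new method: boron-templated ortho-hydroxyalkylation of the electron-rich acylphloroglucinol 7 by 8 gives benzhydrol 9, which loses water to the dearomatised ortho-quinone methide 10 (its hydrogen-bonded enol–ketone unit stays intact and stabilises it); the alkenylboronate, made chiral and more Lewis acidic by exchange with the dibromo-biphenol, binds the quinone-methide oxygen and delivers the alkenyl group with retention of E geometry through a closed six-membered transition state to one face of the exocyclic carbon, which rearomatises ring A and sets C1 as R under catalyst control; C3 of 7 should react in preference to C5 because it is ortho to both hydroxyls (either aryl borate can deliver the aldehyde there) and the chelated ketone localises double-bond character at C3–C4; the closest known reaction type is the chiral biphenol-catalysed multicomponent condensation of electron-rich phenols, aldehydes and alkenylboronates via ortho-quinone methides (a Petasis-type boronate addition), here extended to an acylphloroglucinol and to partners with a free alcohol.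

Step 4
Reactants: 11 4-[(1R,2E,5S)-1-(3-acetyl-2,6-dihydroxy-4-methoxyphenyl)-5-hydroxy-7-phenylhept-2-en-1-yl]phenyl acetate; 12 benzaldehyde
Product: 15 target, via phenol ketone 13 (not isolated), via aldol adduct 14 (not isolated)
Conditions: KOH (50% aq., 15 equiv), 12 (1.5 equiv), EtOH, Ar, 0 °C to rt, 36 h; then cold 1 M HCl to pH 4
Reagents that add atoms: none
Why: Claisen–Schmidt (crossed aldol) condensation: hydroxide first cleaves the aryl acetate, the methyl ketone enolate adds to non-enolisable benzaldehyde, and E1cB dehydration gives the E-enone; neither stereocentre carries a hydrogen acidic enough to be touched.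

**Compound list**

1 | 3-phenylpropanal | O=CCCc1ccccc1 | starting material
2 | allenylboronic acid pinacol ester (4,4,5,5-tetramethyl-2-(propa-1,2-dien-1-yl)-1,3,2-dioxaborolane) | C=C=CB1OC(C)(C)C(C)(C)O1 | starting material
3 | (S)-4,4,5,5-tetramethyl-2-[(1-phenylhex-5-yn-3-yl)oxy]-1,3,2-dioxaborolane | C#CC[C@@H](OB1OC(C)(C)C(C)(C)O1)CCc1ccccc1 | intermediate
4 | (S)-1-phenylhex-5-yn-3-ol | C#CC[C@@H](O)CCc1ccccc1 | intermediate
5 | 2-[(1E,4S)-4-(1,3,2-benzodioxaborol-2-yloxy)-6-phenylhex-1-en-1-yl]-1,3,2-benzodioxaborole | B1(/C=C/C[C@@H](OB2Oc3ccccc3O2)CCc2ccccc2)Oc2ccccc2O1 | intermediate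
6 | [(1E,4S)-4-hydroxy-6-phenylhex-1-en-1-yl]boronic acid | OB(O)/C=C/C[C@@H](O)CCc1ccccc1 | intermediate
7 | 1-(2,4-dihydroxy-6-methoxyphenyl)ethanone | COc1cc(O)cc(O)c1C(C)=O | starting material
8 | 4-formylphenyl acetate (4-acetoxybenzaldehyde) | CC(=O)Oc1ccc(C=O)cc1 | starting material
9 | 4-[(3-acetyl-2,6-dihydroxy-4-methoxyphenyl)(hydroxy)methyl]phenyl acetate (racemic carbinol) | COc1cc(O)c(C(O)c2ccc(OC(C)=O)cc2)c(O)c1C(C)=O | intermediate
10 | 4-[(3-acetyl-2-hydroxy-4-methoxy-6-oxocyclohexa-2,4-dien-1-ylidene)methyl]phenyl acetate (exocyclic alkene geometry not defined) | COC1=CC(=O)C(=Cc2ccc(OC(C)=O)cc2)C(O)=C1C(C)=O | intermediate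
11 | 4-[(1R,2E,5S)-1-(3-acetyl-2,6-dihydroxy-4-methoxyphenyl)-5-hydroxy-7-phenylhept-2-en-1-yl]phenyl acetate | COc1cc(O)c([C@H](/C=C/C[C@@H](O)CCc2ccccc2)c2ccc(OC(C)=O)cc2)c(O)c1C(C)=O | intermediate
12 | benzaldehyde | O=Cc1ccccc1 | starting material
13 | 1-[2,4-dihydroxy-3-[(1R,2E,5S)-5-hydroxy-1-(4-hydroxyphenyl)-7-phenylhept-2-en-1-yl]-6-methoxyphenyl]ethanone | COc1cc(O)c([C@H](/C=C/C[C@@H](O)CCc2ccccc2)c2ccc(O)cc2)c(O)c1C(C)=O | intermediate
14 | 1-[2,4-dihydroxy-3-[(1R,2E,5S)-5-hydroxy-1-(4-hydroxyphenyl)-7-phenylhept-2-en-1-yl]-6-methoxyphenyl]-3-hydroxy-3-phenylpropan-1-one (both epimers at the new carbinol) | COc1cc(O)c([C@H](/C=C/C[C@@H](O)CCc2ccccc2)c2ccc(O)cc2)c(O)c1C(=O)CC(O)c1ccccc1 | intermediate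
15 | (2E)-1-[2,4-dihydroxy-3-[(1R,2E,5S)-5-hydroxy-1-(4-hydroxyphenyl)-7-phenylhept-2-en-1-yl]-6-methoxyphenyl]-3-phenylprop-2-en-1-one | COc1cc(O)c([C@H](/C=C/C[C@@H](O)CCc2ccccc2)c2ccc(O)cc2)c(O)c1C(=O)/C=C/c1ccccc1 | target

**Step count**

Total steps: 4. Longest linear sequence: 4 (1 → 4 → 6 → 11 → 15).

**Steps most likely to fail, with fallbacks**

Step 3 (highest risk). The acetyl group of 7 can chelate boron and erode enantioselectivity, C5 may compete with C3, and the ortho-quinone methide can be trapped by a second molecule of 7. The fallback makes the ring A–C1 bond and the C1 centre by an aromatic Claisen rearrangement with 1,3-chirality transfer and finishes the chain by olefin cross-metathesis. It sets out from 8 (7 and 4 join later) and comes back to the route at 11. Wittig olefination of 8 with Ph3P=CHC(O)CH3 (toluene, 80 °C) gives 4-[(1E)-3-oxobut-1-en-1-yl]phenyl acetate F1. Reduction with (R)-2-methyl-CBS-oxazaborolidine (10 mol %) and BH3·SMe2 (THF, −30 °C) gives 4-[(1E,3S)-3-hydroxybut-1-en-1-yl]phenyl acetate F2. Mitsunobu etherification of F2 with the free, non-chelated 4-OH of 7 (PPh3, DIAD, THF, 0 °C) proceeds with inversion to 4-[(1E,3R)-3-(4-acetyl-3-hydroxy-5-methoxyphenoxy)but-1-en-1-yl]phenyl acetate F3. Heating F3 (PhNEt2, 130 °C, or Eu(fod)3 10 mol %, PhCl, 80 °C) brings about the [3,3] shift through a chair with the methyl group equatorial; migration goes to C3, as known for 4-allyloxy-2-hydroxyaryl ketones, and tautomerisation gives 4-[(1R,2E)-1-(3-acetyl-2,6-dihydroxy-4-methoxyphenyl)but-2-en-1-yl]phenyl acetate F4. Separately, semi-hydrogenation of 4 (H2, Pd/CaCO3 poisoned with Pb(OAc)2, quinoline, EtOAc) gives (S)-1-phenylhex-5-en-3-ol F5. Cross-metathesis of F4 with F5 (3 equiv; second-generation Hoveyda–Grubbs catalyst RuCl2(H2IMes)(=CH–C6H4–2-O-i-Pr), 5 mol %, CH2Cl2, 40 °C) gives 11.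

Step 4. The 4-phenoxide para to the acetyl group lowers the acidity of the methyl ketone, and the 2'-hydroxychalcone can close to the flavanone on work-up. The fallback masks that phenol before the condensation. It sets out from 11 and comes back at 15. MOMCl (1.1 equiv), i-Pr2NEt, CH2Cl2, 0 °C alkylates only the acidic, non-chelated ring A hydroxyl and gives 4-[(1R,2E,5S)-1-[3-acetyl-2-hydroxy-4-methoxy-6-(methoxymethoxy)phenyl]-5-hydroxy-7-phenylhept-2-en-1-yl]phenyl acetate F6. Condensation of F6 with 12 (KOH, EtOH, rt), the standard protocol for 4'-O-protected 2'-hydroxyacetophenones, gives (2E)-1-[2-hydroxy-3-[(1R,2E,5S)-5-hydroxy-1-(4-hydroxyphenyl)-7-phenylhept-2-en-1-yl]-6-methoxy-4-(methoxymethoxy)phenyl]-3-phenylprop-2-en-1-one F7. Brief treatment with 3 M HCl in MeOH at 40 °C removes the acetal and gives 15.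

Step 2. The free alcohol consumes borane, and the hydroxy boronic acid may be hard to free from catechol. The fallback replaces B–H hydroboration by copper-catalysed borylcupration and protonation, which tolerates the alcohol and gives a chromatographable ester. It sets out from 4 and comes back at 6. CuCl (5 mol %), Xantphos (5 mol %), NaOt-Bu (10 mol %), B2pin2 (1.1 equiv), MeOH (2 equiv), THF, rt gives (3S,5E)-1-phenyl-6-(4,4,5,5-tetramethyl-1,3,2-dioxaborolan-2-yl)hex-5-en-3-ol F8. Oxidative removal of the diol (NaIO4, NH4OAc, acetone/H2O, rt) gives 6.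

**Further compounds**

F1 | step 3 | 4-[(1E)-3-oxobut-1-en-1-yl]phenyl acetate | CC(=O)/C=C/c1ccc(OC(C)=O)cc1
F2 | step 3 | 4-[(1E,3S)-3-hydroxybut-1-en-1-yl]phenyl acetate | C[C@H](O)/C=C/c1ccc(OC(C)=O)cc1
F3 | step 3 | 4-[(1E,3R)-3-(4-acetyl-3-hydroxy-5-methoxyphenoxy)but-1-en-1-yl]phenyl acetate | C[C@@H](Oc1cc(O)c(C(C)=O)c(OC)c1)/C=C/c1ccc(OC(C)=O)cc1
F4 | step 3 | 4-[(1R,2E)-1-(3-acetyl-2,6-dihydroxy-4-methoxyphenyl)but-2-en-1-yl]phenyl acetate | COc1cc(O)c([C@H](/C=C/C)c2ccc(OC(C)=O)cc2)c(O)c1C(C)=O
F5 | step 3 | (S)-1-phenylhex-5-en-3-ol | C=CC[C@@H](O)CCc1ccccc1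
F6 | step 4 | 4-[(1R,2E,5S)-1-[3-acetyl-2-hydroxy-4-methoxy-6-(methoxymethoxy)phenyl]-5-hydroxy-7-phenylhept-2-en-1-yl]phenyl acetate | COc1cc(OCOC)c([C@H](/C=C/C[C@@H](O)CCc2ccccc2)c2ccc(OC(C)=O)cc2)c(O)c1C(C)=O
F7 | step 4 | (2E)-1-[2-hydroxy-3-[(1R,2E,5S)-5-hydroxy-1-(4-hydroxyphenyl)-7-phenylhept-2-en-1-yl]-6-methoxy-4-(methoxymethoxy)phenyl]-3-phenylprop-2-en-1-one | COc1cc(OCOC)c([C@H](/C=C/C[C@@H](O)CCc2ccccc2)c2ccc(O)cc2)c(O)c1C(=O)/C=C/c1ccccc1
F8 | step 2 | (3S,5E)-1-phenyl-6-(4,4,5,5-tetramethyl-1,3,2-dioxaborolan-2-yl)hex-5-en-3-ol | CC1(C)OB(/C=C/C[C@@H](O)CCc2ccccc2)OC1(C)C
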